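**Retrosynthetic overview**

- The target, (2S)-2-(2,4-dihydroxyphenyl)-7-hydroxy-6,8-diprenylchroman-4-one (prenyl = 3-methylbut-2-en-1-yl), is traced back to its tris-TBS ether (TBS = tert-butyldimethylsilyl). The pyranone ring C is then cut at C3–C4 and O1–C2, giving a ring-A salicylaldehyde (formyl carbon = C4) and a ring-B arylacetylene (alkyne carbons = C2 and C3).
- Forward, both bonds are made in one flask: rhodium-catalysed hydroacylation of the alkyne by the aldehyde gives the 2'-hydroxychalcone, and a chiral bifunctional thiourea closes it by the chalcone-isomerase-like oxa-Michael addition to the (2S)-flavanone; the two partners are isomerised into the product with no atom lost.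
- Enabling feature: the free phenol O1–H on C8a of ring A, ortho to the formyl carbon C4. As a rhodium aryloxide it directs the C–H activation at C4, and as the only free phenoxide it is then the nucleophile that attacks C2.
- Both aryl partners come from 2,4-dihydroxybenzaldehyde: ring A by di-iodination at C3/C5, double Stille prenylation and silylation of O4; ring B by bis-silylation and one-carbon homologation of the formyl group to the alkyne.
- Order of ring formation: rings A and B are bought; ring C is the only ring made, in the key step.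

Key step: step 6

Remark: of the 9-amino(9-deoxy)epiquinine- and epiquinidine-derived thioureas, whichever pseudoenantiomer delivers the (2S) sense of closure in a pilot run is used.

**Route**

Step 1
Reactants: 1 2,4-dihydroxybenzaldehyde
Product: 2 2,4-dihydroxy-3,5-diiodobenzaldehyde
Conditions: ICl (2.1 equiv), AcOH, rt
Reagents that add atoms: iodine monochloride, ClI
Why: Electrophilic aromatic iodination should take place only at C3 and C5, the two positions ortho/para to both hydroxyl groups, while C6 (meta to both) stays untouched.

Step 2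
Reactants: 2 2,4-dihydroxy-3,5-diiodobenzaldehyde
Product: 3 2,4-dihydroxy-3,5-bis(3-methylbut-2-en-1-yl)benzaldehyde
Conditions: Bu3SnCH2CH=CMe2 (2.6 equiv), Pd(PPh3)4 (cat.), CuI (cat.), DMF, 80 °C
Reagents that add atoms: tributyl(3-methylbut-2-en-1-yl)stannane, CCCC[Sn](CCCC)(CCCC)CC=C(C)C
Why: Double Stille cross-coupling should replace both iodides, since aryl iodides add readily to zerovalent palladium, free phenols are tolerated, and prenylstannanes are expected to transfer the linear (primary) prenyl terminus.

Step 3
Reactants: 3 2,4-dihydroxy-3,5-bis(3-methylbut-2-en-1-yl)benzaldehyde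
Product: 4 4-(TBSO)-2-hydroxy-3,5-diprenylbenzaldehyde
Conditions: TBSCl (1.1 equiv), imidazole, DMF, 0 °C to rt
Reagents that add atoms: tert-butyldimethylsilyl chloride, CC(C)(C)[Si](C)(C)Cl
Why: Imidazole-mediated O-silylation should occur only at O4, the more acidic free phenol, because O2–H is held in a hydrogen bond to the formyl oxygen and is needed free for step 6.

Step 4
Reactants: 1 2,4-dihydroxybenzaldehyde
Product: 5 2,4-bis(TBSO)benzaldehyde
Conditions: TBSCl (2.4 equiv), imidazole, DMF, rt
Reagents that add atoms: tert-butyldimethylsilyl chloride, CC(C)(C)[Si](C)(C)Cl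
Why: Exhaustive O-silylation with excess reagent should cap both phenols, including the hydrogen-bonded one, so that the alkyne partner carries no acidic O–H.

Step 5
Reactants: 5 2,4-bis(TBSO)benzaldehyde
Product: 6 1-ethynyl-2,4-bis(TBSO)benzene
Conditions: Me3SiCHN2, n-BuLi, THF, −78 °C to rt
Reagents that add atoms: trimethylsilyldiazomethane, C[Si](C)(C)C=[N+]=[N-]
Why: Colvin homologation (addition of the lithiated silyldiazomethane, Peterson-type elimination, loss of N2 with 1,2-shift) should turn the aryl aldehyde into the terminal alkyne in one step under non-protic conditions that spare the aryl silyl ethers.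

Step 6
Reactants: 4 4-(TBSO)-2-hydroxy-3,5-diprenylbenzaldehyde; 6 1-ethynyl-2,4-bis(TBSO)benzene
Product: 8 (2S)-7-(TBSO)-2-[2,4-bis(TBSO)phenyl]-6,8-diprenylchroman-4-one, via silylated 2'-hydroxychalcone 7 (not isolated)
Conditions: [RhCl(cod)]2 (2.5 mol %), Fe(C5H4PPh2)2 (dppf, 5 mol %), Na2CO3 (10 mol %), toluene, 80 °C; then 0 °C, 1-[3,5-bis(trifluoromethyl)phenyl]-3-(6'-methoxycinchonan-9-yl)thiourea (15 mol %; epiquinine- or epiquinidine-derived, the one found to give (2S)-8), same flask
Reagents that add atoms: none
Why: Deprotonated O1–H binds monovalent rhodium and directs oxidative addition of the neighbouring formyl C–H bond (a five-membered acyl–rhodium–aryloxide chelate that holds back decarbonylation); syn insertion of the alkyne into Rh–H with rhodium at the unsubstituted carbon, then C–C reductive elimination, gives the (E)-chalcone 7 and thereby the C3–C4 bond, after which the added thiourea closes ring C by oxa-Michael addition of O1 to C2. The closest known reaction types are the rhodium-catalysed tandem alkyne hydroacylation/oxa-Michael route from salicylaldehydes to chroman-4-ones and the bifunctional cinchona-thiourea-catalysed asymmetric cyclisation of 2'-hydroxychalcones, itself a copy of the chalcone isomerase step of flavanone biosynthesis. Ring C closes in the 6-endo-trig mode (O1 onto the enone β-carbon C2). The only new stereocentre, C2, is set by the catalyst: its thiourea N–H bonds hold the enone carbonyl while the quinuclidinium-paired phenoxide is delivered to the Si face of C2, which corresponds to (2S). The step needs regioselective hydroacylation (acyl to the terminal alkyne carbon, secured by the steric and electronic bias of an aryl/H alkyne), chemoselectivity against the two prenyl groups (trisubstituted, non-chelating alkenes that should not insert) and a single acidic site (only O1–H is free, the other three phenols being silyl ethers). Because the closure is reversible, low temperature and a stop before equilibration are relied on to keep the kinetic enantiomer preference.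

Step 7
Reactants: 8 (2S)-7-(TBSO)-2-[2,4-bis(TBSO)phenyl]-6,8-diprenylchroman-4-one
Product: 9 (2S)-2-(2,4-dihydroxyphenyl)-7-hydroxy-6,8-bis(3-methylbut-2-en-1-yl)chroman-4-one
Conditions: Bu4NF, AcOH (1:1, 4 equiv), THF, 0 °C
Reagents that add atoms: none
Why: Fluoride-mediated desilylation should free O7–H, O2'–H and O4'–H, and the acetic acid buffer keeps them protonated so that no phenolate can trigger retro-oxa-Michael opening of ring C, leaving C2 and the prenyl groups untouched.

**Compound list**

1 | 2,4-dihydroxybenzaldehyde | O=Cc1ccc(O)cc1O | starting material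
2 | 2,4-dihydroxy-3,5-diiodobenzaldehyde | O=Cc1cc(I)c(O)c(I)c1O | intermediate
3 | 2,4-dihydroxy-3,5-bis(3-methylbut-2-en-1-yl)benzaldehyde | O=Cc1cc(CC=C(C)C)c(O)c(CC=C(C)C)c1O | intermediate
4 | 4-[(tert-butyldimethylsilyl)oxy]-2-hydroxy-3,5-bis(3-methylbut-2-en-1-yl)benzaldehyde | O=Cc1cc(CC=C(C)C)c(O[Si](C)(C)C(C)(C)C)c(CC=C(C)C)c1O | intermediate
5 | 2,4-bis[(tert-butyldimethylsilyl)oxy]benzaldehyde | O=Cc1ccc(O[Si](C)(C)C(C)(C)C)cc1O[Si](C)(C)C(C)(C)C | intermediate
6 | 1-ethynyl-2,4-bis[(tert-butyldimethylsilyl)oxy]benzene | C#Cc1ccc(O[Si](C)(C)C(C)(C)C)cc1O[Si](C)(C)C(C)(C)C | intermediate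
7 | (E)-1-{4-[(tert-butyldimethylsilyl)oxy]-2-hydroxy-3,5-bis(3-methylbut-2-en-1-yl)phenyl}-3-{2,4-bis[(tert-butyldimethylsilyl)oxy]phenyl}prop-2-en-1-one (formed in the flask in step 6, not isolated) | O=C(/C=C/c1ccc(O[Si](C)(C)C(C)(C)C)cc1O[Si](C)(C)C(C)(C)C)c1cc(CC=C(C)C)c(O[Si](C)(C)C(C)(C)C)c(CC=C(C)C)c1O | intermediate
8 | (2S)-7-[(tert-butyldimethylsilyl)oxy]-2-{2,4-bis[(tert-butyldimethylsilyl)oxy]phenyl}-6,8-bis(3-methylbut-2-en-1-yl)chroman-4-one | CC(C)=CCc1cc2c(c(CC=C(C)C)c1O[Si](C)(C)C(C)(C)C)O[C@H](c1ccc(O[Si](C)(C)C(C)(C)C)cc1O[Si](C)(C)C(C)(C)C)CC2=O | intermediate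
9 | (2S)-2-(2,4-dihydroxyphenyl)-7-hydroxy-6,8-bis(3-methylbut-2-en-1-yl)chroman-4-one | CC(C)=CCc1cc2c(c(CC=C(C)C)c1O)O[C@H](c1ccc(O)cc1O)CC2=O | target

**Step count and risks**

Total step count: 7. Longest linear sequence: 5 steps (steps 1, 2, 3, 6, 7, from 2,4-dihydroxybenzaldehyde).

Steps most likely to fail:

Step 6. The enantiofacial discrimination in the oxa-Michael closure of an unactivated, electron-rich chalcone may be modest, and the amine catalyst may erode it further by reversible ring opening as equilibrium is approached. The fallback sets out from 4 and 6 and comes back at 8; it gives up catalyst control of the closure in favour of a resolution, at the cost of at most half of the material. Aldehyde 4 and alkyne 6 are joined under the same rhodium conditions, and chalcone 7 is closed with an achiral amine base (DBU, cat., toluene, rt) to the racemic flavanone, 7-(TBSO)-2-[2,4-bis(TBSO)phenyl]-6,8-diprenylchroman-4-one F1. F1 is then resolved kinetically by asymmetric transfer hydrogenation (RuCl(p-cymene)[(R,R)-TsDPEN] (cat.), HCO2H/Et3N, EtOAc, rt, stopped near half conversion). The (2R)-ketone is expected to be reduced faster, to the cis-configured (2R,4R)-7-(TBSO)-2-[2,4-bis(TBSO)phenyl]-6,8-diprenylchroman-4-ol F2, which is separated by chromatography from the unreacted (2S)-ketone 8. The ligand antipode that leaves 8 is to be confirmed on a small sample of F1.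

Step 2. Allylic transposition at the prenyl–palladium stage may give 1,1-dimethylallyl isomers, and protodeiodination may compete at the hindered C3–I bond between two oxygens. The fallback sets out from 2 and comes back at 3; it brings in the side chains as symmetrical allyl groups and builds the trisubstituted alkene afterwards. Diiodide 2 is coupled with allyltributylstannane (Pd(PPh3)4 (cat.), CuI (cat.), DMF, 80 °C) to 2,4-dihydroxy-3,5-di(prop-2-en-1-yl)benzaldehyde F3. Double cross-metathesis of F3 with excess 2-methylbut-2-ene (second-generation Grubbs catalyst RuCl2(=CHPh)(H2IMes)(PCy3), CH2Cl2, 40 °C) should then give 3.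

Step 5. The ortho silyl group may migrate from the phenol oxygen to the transient benzylic alkoxide, or the lithiated reagent may attack silicon; either would stall the elimination that leads to the alkyne. The fallback sets out from 5 and comes back at 6; it uses the Corey–Fuchs sequence, which passes through no alkoxide. Aldehyde 5 is converted with CBr4/PPh3 (CH2Cl2, 0 °C) into 1-(2,2-dibromoethenyl)-2,4-bis(TBSO)benzene F4. Treatment of F4 with n-BuLi (2.1 equiv, THF, −78 °C, then aq NH4Cl) should give 6 by bromine–lithium exchange and Fritsch–Buttenberg–Wiechell rearrangement.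

**Further compounds**

F1 | step 6 | racemic 7-[(tert-butyldimethylsilyl)oxy]-2-{2,4-bis[(tert-butyldimethylsilyl)oxy]phenyl}-6,8-bis(3-methylbut-2-en-1-yl)chroman-4-one | CC(C)=CCc1cc2c(c(CC=C(C)C)c1O[Si](C)(C)C(C)(C)C)OC(c1ccc(O[Si](C)(C)C(C)(C)C)cc1O[Si](C)(C)C(C)(C)C)CC2=O
F2 | step 6 | (2R,4R)-7-[(tert-butyldimethylsilyl)oxy]-2-{2,4-bis[(tert-butyldimethylsilyl)oxy]phenyl}-6,8-bis(3-methylbut-2-en-1-yl)chroman-4-ol | CC(C)=CCc1cc2c(c(CC=C(C)C)c1O[Si](C)(C)C(C)(C)C)O[C@@H](c1ccc(O[Si](C)(C)C(C)(C)C)cc1O[Si](C)(C)C(C)(C)C)C[C@H]2O
F3 | step 2 | 2,4-dihydroxy-3,5-di(prop-2-en-1-yl)benzaldehyde | O=Cc1cc(CC=C)c(O)c(CC=C)c1O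
F4 | step 5 | 1-(2,2-dibromoethenyl)-2,4-bis[(tert-butyldimethylsilyl)oxy]benzene | BrC(Br)=Cc1ccc(O[Si](C)(C)C(C)(C)C)cc1O[Si](C)(C)C(C)(C)C
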